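Remark on the chemistry: full O-demethylation of the coupled leuco compound frees four phenolic hydroxyls, so the substrate of the last oxidation is treated as a tetraphenol (13), of which only the two rings on C7 can become the quinone methide.

Remark on the chemistry: ring A is taken from the bromo-iodo arene 1 and not from a dibromide, so that the Suzuki site is fixed by halogen identity as well as by hindrance; the precursor of the key step (6) is unchanged by this choice.

## Structural features

Selaginellin U (14) is an achiral C34 polyphenol built around one 1,2,3,4-tetrasubstituted benzene, ring A, which carries a methyl group on C1, a (4-hydroxyphenyl)ethynyl group on C2, the exocyclic carbon C7 on C3 and a 4-hydroxyphenyl ring (ring B) on C4; C5 and C6 bear hydrogen. C7 is a fully substituted sp2 carbon that holds one 4-hydroxyphenyl ring and is doubly bonded to C4 of a cyclohexa-2,5-dienone, so the two rings on C7 are the phenol half and the quinone methide half of a fuchsone. The dienone ring is symmetric about the C7=C axis, so this double bond has no configuration and the molecule has no stereocentre; hence no stereocentres stand next to each other, and the hindered C3–C7 and C4–ring B axes are not defined stereo-elements. The fragile groups are the quinone methide (electrophilic at C7 and ionised to a triaryl cation by acid), the three free phenols (easily oxidised) and the diaryl alkyne on C2, which lies ortho to C7 and can trap a cation formed there or add Lewis acids. The real difficulty is the crowding of three different carbon substituents on the adjacent atoms C2, C3 and C4: each has to be placed regiospecifically, the bonds to C7 and to C2 have to be made between two ortho neighbours, and cationic chemistry at C7 must never coincide with strong acid and the alkyne. The key step uses the fact that the two rings on C7 are the same para-oxygenated six-membered ring in two oxidation states: one hydride added to C7 turns the fuchsone into a symmetric bis(4-hydroxyphenyl)methyl group on C3 of ring A. That leuco group is exactly what two para attacks of phenol on an aldehyde carbon attached to C3 would deliver.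

## Logic of the disconnections

14 ⇒ 13. No skeletal bond is cut. The C7=C double bond and the ring carbonyl are traced back to a C7–H bond and a fourth phenolic O–H. The reason is that the quinone methide is the most sensitive group and is best made last; in 13 the two rings on C7 become identical, which opens the symmetric disconnection further back. The forward step must remove hydride from C7 in the presence of four phenols and an alkyne and must stop at the quinone methide.

13 ⇒ 12. The two O–CH3 bonds on ring B and on the alkynyl aryl ring are the ones set aside. These oxygens come from commercial methoxy building blocks and must stay masked through the organometallic, acidic and coupling steps. The demand is an ether cleavage that leaves the diaryl alkyne and the C7–H bond intact, which is why it is placed while C7 is still sp3.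

12 ⇒ 10 + 11. The C2–C(sp) bond is cut. Installing the alkyne only after all cationic chemistry at C7 removes any chance of cation–alkyne cyclisation and takes nine carbons off in one operation. The forward coupling must succeed at a C–Br bond flanked by the methyl group and the diarylmethyl group, with two free phenols present.

10 ⇒ 6 + two molecules of 7. Both C7–aryl bonds are cut. This removes twelve carbons and both C7 rings at once and reduces the crowded triarylmethane to an aldehyde on C3. The forward step must attack the para carbon of 7 twice, must push a di-ortho-substituted carbonyl to full conversion, must capture the intermediate cation intermolecularly, and must leave the C2 bromide and the ring B ether untouched.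

6 ⇒ 4 + 5. The C4–ring B biaryl bond is cut. The two halogens ortho to the formyl group of 4 differ in kind (iodide against bromide) and in hindrance (one ortho neighbour against two), so a single arylation can be directed to C4 while the bromide is kept for the alkyne. The forward coupling must stop after one aryl transfer.

4 ⇒ 1. The C3–C7 bond is cut, using a one-carbon formyl donor. The ring C–H of 1 that lies between the two halogens is by far the most acidic, so deprotonation there fixes the whole substitution pattern of ring A from a commercial toluene. The forward step must keep the 2,6-dihaloaryl anion cold enough to avoid loss of lithium halide and halogen migration.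

## Other disconnections considered

Alternative 1: The cut goes through ring A itself. C2–C3, C4–C5 and C6–C1 are disconnected to three alkynes: the propargylic alcohol A2 (C3, C4, C7 and all three anisyl rings), the propynylboronate A3 (methyl, C1, C2) and acetylene A4 (C5, C6).
- Forward step: A2 and A3 would exchange an alkoxy group to give a mixed boronate that tethers two triple bonds. Cp*RuCl(cod) would couple them oxidatively to a ruthenacycle, A4 would insert, and reductive elimination would close ring A, leaving boron on C2 inside the oxaborole A1.
- In favour: the four contiguous substituents are placed by the tether and not by arene substitution rules. C7 arrives as a carbinol, so the final demethylation could ionise it straight to the quinone methide with no oxidant; on oxidation-state economy this is better than the chosen plan. The count could be four or five steps, which is also better on paper.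
- Against: the tether has to form on a tertiary, doubly benzylic propargylic alcohol that is hindered and ionises easily. The diarylcarbinol carbon and an internal aryl alkyne must sit together in the metallacycle. A4 can trimerise on its own. Boron in A1 is flanked by methyl and the quaternary C3, so the alkyne must still enter at the most crowded carbon by a less usual coupling.
- Comparison: on structure the two plans are equal in leaving the C2 alkynylation to a hindered coupling. On mechanism the chosen plan spreads the risk over reaction types with broad precedent, whereas this alternative stakes ring A on one organometallic cascade at the edge of its usual scope. On step economy the alternative is the better of the two.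

Alternative 2: The cut takes C4–ring B and C3–C7 across the C3–C4 bond of an aryne.
- Forward step: the fluoroarene A6, which already carries the C2 alkyne and has fluorine on C4, would be deprotonated at C3 between fluorine and the alkynyl group. Loss of lithium fluoride would give the C3–C4 aryne. The Grignard reagent A7 would add at C4 so that the new carbanion sits on C3 next to the electron-withdrawing sp carbon, and carboxylation would give the acid A5.
- In favour: the alkyne is installed first by an unhindered Sonogashira coupling, which is better than the chosen plan, where that coupling is the most crowded step. Two ring A bonds form in one flask. C7 enters at the acid level and can reach the quinone methide through a carbinol without an oxidant. About five steps are needed, one fewer than the chosen plan.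
- Against: the site of Grignard addition rests on the modest inductive bias of an alkynyl group and not on a strong director. The deprotonation must choose C3 over C5, the other carbon ortho to fluorine. Aryl metals can add across the triple bond. A5 must then accept two aryl nucleophiles at a carbonyl flanked by alkynyl and aryl groups, where the second addition is likely to be slow.
- Comparison: on structure the chosen plan places every ring A substituent by halogen identity and C–H acidity, which is less ambiguous. On mechanism it brings C7 in as an aldehyde, a far less hindered electrophile than an ester or diaryl ketone. On step economy and in avoiding a final oxidation the alternative is the equal or the better.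

Alternative 3: The cut opens ring A along C1–C6 and C3–C4 into two three-carbon pieces: the bis-silyl dienol ether A9 (C1, C2, C3 with the methyl group and the ester carbon C7) and the β-ketoacetal A10 (C4, C5, C6 and ring B).
- Forward step: TiCl4 would ionise the acetal, the terminal diene carbon of A9 would attack it (C1–C6), the central carbon would add to the aryl ketone (C3–C4), and loss of methanol and water would aromatise the ring to the salicylate A8.
- In favour: the 1,2,3,4-pattern is written into the polarity of two acyclic partners, so the regiochemistry of ring A is as secure as in the chosen plan or more so. The C2 hydroxyl is a ready handle, as its triflate, for the alkyne. No cryogenic aryllithium is needed and the inputs are cheap. C7 again needs no final oxidant, which is better.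
- Against: it is the longest of the four. Two silylations to reach A9, the preparation of A10, the cyclisation, triflation, a hindered alkynylation, conversion of a di-ortho-substituted benzoate into a diaryl carbinol and demethylation add up to about eight or nine steps. Aryl ketones are the weaker electrophiles in this cyclisation, and the ester arylation meets the same steric wall as in alternative 2.
- Comparison: on mechanism the ring construction is an established formal [3+3] type and is equal in reliability to the steps of the chosen plan. On structure it is equal or better in regiochemical certainty. On step economy, and at the crowded ester, it is clearly worse.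

Key step: step 3

## Route

Step 1
Reactants: 1 2-bromo-4-iodotoluene
Product: 4 2-bromo-6-iodo-3-methylbenzaldehyde, via aryllithium 2 (not isolated), via lithium hemiaminolate 3 (not isolated)
Conditions: LiN(i-Pr)2 (1.1 equiv), THF, −78 °C; DMF, −78 °C; aq. HCl
Reagents that add atoms: N,N-dimethylformamide, CN(C)C=O
Why: Directed deprotonation between two halogens followed by formylation of the aryllithium with a formamide; the C–H between Br and I is the most acidic ring proton, the amide base does not undergo halogen–lithium exchange, and at −78 °C the anion already sits at its most stabilised position, so neither halogen migration nor loss of lithium halide to an aryne should intervene before DMF gives 3, which collapses to the aldehyde on acidic work-up.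

Step 2
Reactants: 4 2-bromo-6-iodo-3-methylbenzaldehyde; 5 4-methoxyphenylboronic acid
Product: 6 2-bromo-6-(4-methoxyphenyl)-3-methylbenzaldehyde
Conditions: Pd(PPh3)4 (3 mol %), Na2CO3 (2 equiv), DME/H2O, 70 °C
Reagents that add atoms: none
Why: Suzuki–Miyaura coupling; zerovalent palladium inserts into the C–I bond, which has a single ortho neighbour, much faster than into the C–Br bond flanked by the formyl and methyl groups, so one aryl group should enter at C6 only; the aldehyde tolerates aqueous carbonate.

Step 3
Reactants: 6 2-bromo-6-(4-methoxyphenyl)-3-methylbenzaldehyde; 7 phenol (large excess, two molecules incorporated)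
Product: 10 4,4'-{[2-bromo-6-(4-methoxyphenyl)-3-methylphenyl]methylene}diphenol, via benzhydrol 8 (not isolated), via quinone methide 9 (not isolated)
Conditions: 7 (15 equiv, as melt), MeSO3H (1 equiv), 50 °C
Reagents that add atoms: none
Why: Protonation of the aldehyde of 6 lets the para carbon of 7 attack the carbonyl carbon (C7) to give benzhydrol 8, which loses water under the acid to the para-hydroxybenzhydryl cation, the O-protonated form of quinone methide 9; a second molecule of 7 adds through its para carbon and rearomatises to 10. The closest known reaction type is the acid-catalysed bisphenol condensation of aromatic aldehydes with phenols to bis(4-hydroxyphenyl)arylmethanes, a double Friedel–Crafts hydroxyarylation. Two C7–aryl bonds are formed, no ring is closed, and no stereocentre arises because C7 ends with two identical 4-hydroxyphenyl groups. The step needs para attack twice: the electrophile carries Br and the anisyl ring in both ortho positions, which should keep it away from the crowded ortho carbons of 7, and the reversibility of Friedel–Crafts alkylation under acid should drain any ortho,para isomer towards the para,para product. The second selectivity is intermolecular capture against closure of the cation onto ring B to a 9-arylfluorene; the ring B carbons within reach are meta to the methoxy group and not activated, whereas 7 is the reaction medium. The aryl bromide, the aryl methyl ether and the ring A methyl group are inert to MeSO3H at this temperature, and no alkyne is yet present to trap the cation.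

Step 4
Reactants: 10 4,4'-{[2-bromo-6-(4-methoxyphenyl)-3-methylphenyl]methylene}diphenol; 11 4-ethynylanisole
Product: 12 4,4'-({6-(4-methoxyphenyl)-2-[(4-methoxyphenyl)ethynyl]-3-methylphenyl}methylene)diphenol
Conditions: PdCl2(PhCN)2 (5 mol %), [HP(t-Bu)3]BF4 (10 mol %), CuI (5 mol %), i-Pr2NH, 1,4-dioxane, 60 °C, slow addition of 11 (1.5 equiv), degassed
Reagents that add atoms: none
Why: Sonogashira coupling; the bulky, electron-rich P(t-Bu)3 gives a monoligated zerovalent palladium species able to insert into di-ortho-substituted aryl bromides, the amine base leaves the two phenols largely un-ionised, and slow addition of 11 under exclusion of air limits its oxidative homocoupling; the C7–H bond and the methyl ethers are untouched.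

Step 5
Reactants: 12 4,4'-({6-(4-methoxyphenyl)-2-[(4-methoxyphenyl)ethynyl]-3-methylphenyl}methylene)diphenol
Product: 13 4,4'-({6-(4-hydroxyphenyl)-2-[(4-hydroxyphenyl)ethynyl]-3-methylphenyl}methylene)diphenol
Conditions: BBr3 (8 equiv), CH2Cl2, −78 → 0 °C; ice-water
Reagents that add atoms: none
Why: Lewis-acid cleavage of aryl methyl ethers; BBr3 binds each anisole oxygen and bromide removes the methyl group by SN2 attack, and the aryloxyboranes are hydrolysed on work-up. The methoxy groups are para and not ortho to the alkyne, so no borylative cyclisation onto the triple bond is open, and C7 is still an sp3 C–H, so no cation stands next to the alkyne while the Lewis acid is present.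

Step 6
Reactants: 13 4,4'-({6-(4-hydroxyphenyl)-2-[(4-hydroxyphenyl)ethynyl]-3-methylphenyl}methylene)diphenol
Product: 14 selaginellin U, 4-[{6-(4-hydroxyphenyl)-2-[(4-hydroxyphenyl)ethynyl]-3-methylphenyl}(4-hydroxyphenyl)methylidene]cyclohexa-2,5-dien-1-one
Conditions: DDQ (1.05 equiv), 1,4-dioxane, rt
Reagents that add atoms: none
Why: Dehydrogenation of a leuco bis(4-hydroxyphenyl)arylmethane to its fuchsone by a high-potential quinone; DDQ takes hydride from C7, the only C–H activated by two para-hydroxyphenyl rings, and the resulting carbenium ion loses a phenolic proton to give the para-quinone methide. The two rings on C7 are identical, so it does not matter which becomes the dienone, and one equivalent at room temperature in a non-nucleophilic solvent should leave the ring B phenol, the alkynyl phenol, the alkyne and the ring A methyl group alone.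

## Compound list

1 | 2-bromo-4-iodotoluene (2-bromo-4-iodo-1-methylbenzene) | Cc1ccc(I)cc1Br | starting material
2 | (2-bromo-6-iodo-3-methylphenyl)lithium | [Li]c1c(I)ccc(C)c1Br | intermediate (not isolated)
3 | lithium (2-bromo-6-iodo-3-methylphenyl)(dimethylamino)methanolate | [Li+].[O-]C(N(C)C)c1c(I)ccc(C)c1Br | intermediate (not isolated)
4 | 2-bromo-6-iodo-3-methylbenzaldehyde | Cc1ccc(I)c(C=O)c1Br | intermediate
5 | 4-methoxyphenylboronic acid | COc1ccc(B(O)O)cc1 | starting material
6 | 2-bromo-6-(4-methoxyphenyl)-3-methylbenzaldehyde | Cc1ccc(-c2ccc(OC)cc2)c(C=O)c1Br | intermediate
7 | phenol | Oc1ccccc1 | starting material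
8 | 4-{[2-bromo-6-(4-methoxyphenyl)-3-methylphenyl](hydroxy)methyl}phenol | Cc1ccc(-c2ccc(OC)cc2)c(C(O)c2ccc(O)cc2)c1Br | intermediate (not isolated)
9 | 4-{[2-bromo-6-(4-methoxyphenyl)-3-methylphenyl]methylidene}cyclohexa-2,5-dien-1-one | Cc1ccc(-c2ccc(OC)cc2)c(C=C2C=CC(=O)C=C2)c1Br | intermediate (not isolated)
10 | 4,4'-{[2-bromo-6-(4-methoxyphenyl)-3-methylphenyl]methylene}diphenol | Cc1ccc(-c2ccc(OC)cc2)c(C(c2ccc(O)cc2)c2ccc(O)cc2)c1Br | intermediate
11 | 4-ethynylanisole (1-ethynyl-4-methoxybenzene) | C#Cc1ccc(OC)cc1 | starting material
12 | 4,4'-({6-(4-methoxyphenyl)-2-[(4-methoxyphenyl)ethynyl]-3-methylphenyl}methylene)diphenol | Cc1ccc(-c2ccc(OC)cc2)c(C(c2ccc(O)cc2)c2ccc(O)cc2)c1C#Cc1ccc(OC)cc1 | intermediate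
13 | 4,4'-({6-(4-hydroxyphenyl)-2-[(4-hydroxyphenyl)ethynyl]-3-methylphenyl}methylene)diphenol | Cc1ccc(-c2ccc(O)cc2)c(C(c2ccc(O)cc2)c2ccc(O)cc2)c1C#Cc1ccc(O)cc1 | intermediate
14 | selaginellin U, 4-[{6-(4-hydroxyphenyl)-2-[(4-hydroxyphenyl)ethynyl]-3-methylphenyl}(4-hydroxyphenyl)methylidene]cyclohexa-2,5-dien-1-one | Cc1ccc(-c2ccc(O)cc2)c(C(=C2C=CC(=O)C=C2)c2ccc(O)cc2)c1C#Cc1ccc(O)cc1 | target

## Step count and least certain steps

Total step count: 6. Longest linear sequence: 6 steps (1 → 14); 5, 7 and 11 enter as commercial partners.

Step 3 (key step). What may go wrong: attack on a carbonyl flanked by Br and the anisyl ring may be slow. Side processes could then compete: loss of para selectivity on 7, closure of the benzhydryl cation onto ring B, or acid-driven oligomerisation. The fallback sets out from 6 and comes back to the route at 13; it makes the two C7–aryl bonds one at a time, so that the first is formed by carbonyl addition with the para position fixed in the reagent. Addition of 4-methoxyphenylmagnesium bromide (the reagent A7; THF, 0 °C) to 6 should give racemic [2-bromo-6-(4-methoxyphenyl)-3-methylphenyl](4-methoxyphenyl)methanol F1. Ionisation of F1 with CF3CO2H in CH2Cl2 at 0 °C in the presence of excess 7 should give racemic 4-{[2-bromo-6-(4-methoxyphenyl)-3-methylphenyl](4-methoxyphenyl)methyl}phenol F2 by a single, mild Friedel–Crafts alkylation. The coupling of step 4 with 11 would then give racemic 4-[{6-(4-methoxyphenyl)-2-[(4-methoxyphenyl)ethynyl]-3-methylphenyl}(4-methoxyphenyl)methyl]phenol F3, and the BBr3 treatment of step 5 would cleave its three methyl ethers to 13, where the C7 stereocentre disappears. The cost is one extra step.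

Step 4. What may go wrong: insertion and transmetalation at the C–Br bond between the methyl and diarylmethyl groups may be slow, so that oxidative homocoupling of 11 consumes the alkyne, and the free phenols may bind copper. The fallback sets out from 10 and comes back at 13; it removes the protic groups and replaces the copper-amine manifold by an alkynylzinc. Methylation of 10 (MeI, K2CO3, acetone) should give 3-bromo-2-[bis(4-methoxyphenyl)methyl]-4'-methoxy-4-methyl-1,1'-biphenyl F4. Deprotonation of 11 with n-BuLi and addition of ZnCl2 should give chlorido[(4-methoxyphenyl)ethynyl]zinc F5. Negishi coupling of F4 with F5 (Pd(P(t-Bu)3)2, THF, 60 °C) should give 2-[bis(4-methoxyphenyl)methyl]-4'-methoxy-3-[(4-methoxyphenyl)ethynyl]-4-methyl-1,1'-biphenyl F6, and BBr3 would then cleave all four methyl ethers to 13. The cost is one extra step.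

Step 5. What may go wrong: BBr3 or the HBr it releases may add across the electron-rich diaryl alkyne, or the acid may promote hydroarylation of the alkyne by a C7 aryl ring; cleavage may also stall because the free phenols tie up reagent. The fallback sets out from 10 and comes back at 13; it moves the demethylation ahead of the alkyne and brings the last oxygen in under a fluoride-labile group. BBr3 on 10 should give 4,4'-{[2-bromo-6-(4-hydroxyphenyl)-3-methylphenyl]methylene}diphenol F7. Coupling of F7 with commercial tert-butyl(4-ethynylphenoxy)dimethylsilane under the conditions of step 4 should give 4,4'-({2-[(4-{[tert-butyl(dimethyl)silyl]oxy}phenyl)ethynyl]-6-(4-hydroxyphenyl)-3-methylphenyl}methylene)diphenol F8, and Bu4NF in THF would release 13. The cost is one extra step.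

Step 6. What may go wrong: the oxidant may attack the two phenols that are not on C7 (phenoxyl radical coupling), or the quinone methide may be over-oxidised or add a nucleophile. The fallback sets out from 12 and comes back at 14; it oxidises while the ring B and alkynyl oxygens are still methyl ethers, so that only the two C7 phenols are free. DDQ on 12 should give 4-[{6-(4-methoxyphenyl)-2-[(4-methoxyphenyl)ethynyl]-3-methylphenyl}(4-hydroxyphenyl)methylidene]cyclohexa-2,5-dien-1-one F9. BBr3 in CH2Cl2 would then hold F9 as its O-borylated triaryl cation, a species too stabilised to attack the alkyne, while the two methyl ethers are cleaved, and aqueous work-up would return the quinone methide 14. The step count is unchanged.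

## Further compounds

F1 | step 3 | [2-bromo-6-(4-methoxyphenyl)-3-methylphenyl](4-methoxyphenyl)methanol (racemic) | Cc1ccc(-c2ccc(OC)cc2)c(C(O)c2ccc(OC)cc2)c1Br
F2 | step 3 | 4-{[2-bromo-6-(4-methoxyphenyl)-3-methylphenyl](4-methoxyphenyl)methyl}phenol (racemic) | Cc1ccc(-c2ccc(OC)cc2)c(C(c2ccc(OC)cc2)c2ccc(O)cc2)c1Br
F3 | step 3 | 4-[{6-(4-methoxyphenyl)-2-[(4-methoxyphenyl)ethynyl]-3-methylphenyl}(4-methoxyphenyl)methyl]phenol (racemic) | Cc1ccc(-c2ccc(OC)cc2)c(C(c2ccc(OC)cc2)c2ccc(O)cc2)c1C#Cc1ccc(OC)cc1
F4 | step 4 | 3-bromo-2-[bis(4-methoxyphenyl)methyl]-4'-methoxy-4-methyl-1,1'-biphenyl | Cc1ccc(-c2ccc(OC)cc2)c(C(c2ccc(OC)cc2)c2ccc(OC)cc2)c1Br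
F5 | step 4 | chlorido[(4-methoxyphenyl)ethynyl]zinc | COc1ccc(C#C[Zn]Cl)cc1
F6 | step 4 | 2-[bis(4-methoxyphenyl)methyl]-4'-methoxy-3-[(4-methoxyphenyl)ethynyl]-4-methyl-1,1'-biphenyl | Cc1ccc(-c2ccc(OC)cc2)c(C(c2ccc(OC)cc2)c2ccc(OC)cc2)c1C#Cc1ccc(OC)cc1
F7 | step 5 | 4,4'-{[2-bromo-6-(4-hydroxyphenyl)-3-methylphenyl]methylene}diphenol | Cc1ccc(-c2ccc(O)cc2)c(C(c2ccc(O)cc2)c2ccc(O)cc2)c1Br
F8 | step 5 | 4,4'-({2-[(4-{[tert-butyl(dimethyl)silyl]oxy}phenyl)ethynyl]-6-(4-hydroxyphenyl)-3-methylphenyl}methylene)diphenol | Cc1ccc(-c2ccc(O)cc2)c(C(c2ccc(O)cc2)c2ccc(O)cc2)c1C#Cc1ccc(O[Si](C)(C)C(C)(C)C)cc1
F9 | step 6 | 4-[{6-(4-methoxyphenyl)-2-[(4-methoxyphenyl)ethynyl]-3-methylphenyl}(4-hydroxyphenyl)methylidene]cyclohexa-2,5-dien-1-one | Cc1ccc(-c2ccc(OC)cc2)c(C(=C2C=CC(=O)C=C2)c2ccc(O)cc2)c1C#Cc1ccc(OC)cc1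
A1 | alternative 1 | 1-isopropoxy-3,3,4-tris(4-methoxyphenyl)-7-methyl-1,3-dihydro-2,1-benzoxaborole | Cc1ccc(-c2ccc(OC)cc2)c2c1B(OC(C)C)OC2(c1ccc(OC)cc1)c1ccc(OC)cc1
A2 | alternative 1 | 1,1,3-tris(4-methoxyphenyl)prop-2-yn-1-ol | COc1ccc(C#CC(O)(c2ccc(OC)cc2)c2ccc(OC)cc2)cc1
A3 | alternative 1 | diisopropyl prop-1-yn-1-ylboronate | CC#CB(OC(C)C)OC(C)C
A4 | alternative 1 | acetylene | C#C
A5 | alternative 2 | 6-(4-methoxyphenyl)-2-[(4-methoxyphenyl)ethynyl]-3-methylbenzoic acid | Cc1ccc(-c2ccc(OC)cc2)c(C(=O)O)c1C#Cc1ccc(OC)cc1
A6 | alternative 2 | 4-fluoro-2-[(4-methoxyphenyl)ethynyl]-1-methylbenzene | Cc1ccc(F)cc1C#Cc1ccc(OC)cc1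
A7 | alternative 2 | 4-methoxyphenylmagnesium bromide | COc1ccc([Mg]Br)cc1
A8 | alternative 3 | methyl 2-hydroxy-6-(4-methoxyphenyl)-3-methylbenzoate | COC(=O)c1c(O)c(C)ccc1-c1ccc(OC)cc1
A9 | alternative 3 | 1-methoxy-1,3-bis(trimethylsilyloxy)penta-1,3-diene | CC=C(O[Si](C)(C)C)C=C(OC)O[Si](C)(C)C
A10 | alternative 3 | 3,3-dimethoxy-1-(4-methoxyphenyl)propan-1-one | COc1ccc(C(=O)CC(OC)OC)cc1
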